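**Assumptions (one line each)**
- The target has no stereocentres. The only stereo-element is the trisubstituted (E)-alkene, so "single enantiomer" is trivially satisfied.
- Reading the SMILES, the ring CH2 is trans to the (CH2)6Ph chain and cis to the vinylic CH3, which is E.
- 4-Hydroxy-5,6-dimethyl-2H-pyran-2-one (compound 1) is taken as commercially available.
- Simple reagents are described by name and SMILES in each step. Only starting materials, intermediates and the target are numbered.

**Retrosynthesis**
- The C1'–C2' bond is cut by a Negishi-type coupling of the lateral (6-CH2) zinc species of a 3,4-dimethoxy-5,6-dimethyl-2-pyranone with an (E)-trisubstituted alkenyl iodide.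
- The alkenyl iodide comes from Zr-catalysed syn-carboalumination and iodination of 8-phenyl-1-octyne. This sets the E geometry, with I cis to Me. The alkyne comes from (6-bromohexyl)benzene and acetylide.
- The pyranone is already formed in commercial 4-hydroxy-5,6-dimethylpyranone. Only the O-methyl groups need installing: 4-O-methylation, then C3 iodination and Cu-catalysed methoxylation.
- No ring is formed in the route.

---

**Step 1**
Reactants: 1, 4-hydroxy-5,6-dimethyl-2H-pyran-2-one
Product: 2, 4-methoxy-5,6-dimethyl-2H-pyran-2-one
Conditions: Me2SO4, K2CO3, acetone, reflux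
Reagents that add atoms: dimethyl sulfate, COS(=O)(=O)OC
Why: The vinylogous acid is the most acidic site and is O-alkylated under SN2 conditions. This is a standard enol-ether formation, and no stereocentre is involved.

**Step 2**
Reactants: 2
Product: 3, 3-iodo-4-methoxy-5,6-dimethyl-2H-pyran-2-one
Conditions: NIS, MeCN, rt, dark
Reagents that add atoms: N-iodosuccinimide, O=C1CCC(=O)N1I
Why: C3 is the only ring C–H and is the nucleophilic enol-ether carbon, so electrophilic iodination (SEAr-type) is regioselective. The methyl groups are untouched without a radical initiator.

**Step 3**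
Reactants: 3
Product: 4, 3,4-dimethoxy-5,6-dimethyl-2H-pyran-2-one
Conditions: CuI (10 mol %), 3,4,7,8-tetramethyl-1,10-phenanthroline (20 mol %), Cs2CO3, MeOH, toluene, 100 °C
Reagents that add atoms: methanol, CO
Why: This is a Cu-catalysed Ullmann-type C–O coupling of a vinyl iodide with methanol. The mild carbonate base avoids attack of methoxide on the lactone.

**Step 4**
Reactants: 5, (6-bromohexyl)benzene
Product: 6, 8-phenyloct-1-yne
Conditions: lithium acetylide–ethylenediamine complex, DMSO, rt
Reagents that add atoms: lithium acetylide·ethylenediamine, [Li]C#C.NCCN
Why: This is an SN2 alkylation of acetylide at a primary bromide, which gives the terminal alkyne directly.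

**Step 5**
Reactants: 6
Product: 7, (E)-1-iodo-2-methyl-8-phenyloct-1-ene
Conditions: (i) AlMe3, Cp2ZrCl2 (10 mol %), ClCH2CH2Cl, 0 °C to rt; (ii) I2, THF, −30 to 0 °C
Reagents that add atoms: trimethylaluminium, C[Al](C)C; iodine, II
Why: Zr-catalysed methylalumination (Negishi carboalumination) adds Me and Al syn across the terminal alkyne with Me on the internal carbon. Iodinolysis retains configuration, so I ends up cis to Me and trans to the chain (E). This fixes the alkene geometry of the target.

**Step 6**
Reactants: 4, 7
Product: 8, lehualide E
Conditions: (i) LDA, THF, −78 °C; (ii) ZnBr2, −78 to 0 °C; (iii) 7, Pd(PPh3)4 (5 mol %), THF, 50 °C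
Reagents that add atoms: none (Li, Zn and I are lost as salts)
Why: The 6-CH3 is the only methyl conjugated to the lactone carbonyl (dienolate-type), so LDA deprotonates it selectively. Transmetalation to zinc followed by Pd-catalysed Negishi sp3–sp2 coupling retains the alkene geometry from 7 and forms no new stereocentre.

---

**Compound list**

| No. | Name | SMILES | Role |
|---|---|---|---|
| 1 | 4-hydroxy-5,6-dimethyl-2H-pyran-2-one | Cc1oc(=O)cc(O)c1C | starting material |
| 2 | 4-methoxy-5,6-dimethyl-2H-pyran-2-one | COc1cc(=O)oc(C)c1C | intermediate |
| 3 | 3-iodo-4-methoxy-5,6-dimethyl-2H-pyran-2-one | COc1c(I)c(=O)oc(C)c1C | intermediate |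
| 4 | 3,4-dimethoxy-5,6-dimethyl-2H-pyran-2-one | COc1c(OC)c(=O)oc(C)c1C | intermediate |
| 5 | (6-bromohexyl)benzene | BrCCCCCCc1ccccc1 | starting material |
| 6 | 8-phenyloct-1-yne | C#CCCCCCCc1ccccc1 | intermediate |
| 7 | (E)-1-iodo-2-methyl-8-phenyloct-1-ene | I/C=C(\C)CCCCCCc1ccccc1 | intermediate |
| 8 | lehualide E | COc1c(C)c(C/C=C(\C)CCCCCCc2ccccc2)oc(=O)c1OC | target |

**Step count:** 6 steps in total. The longest linear sequence is 4 steps (1 → 2 → 3 → 4 → 8).

**Three steps most likely to fail**
1. **Step 6 (lateral zincation and Negishi coupling).** The extended zinc dienolate may couple at ring carbons rather than the CH2, and the product's skipped CH2 can isomerise into conjugation with the ring.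
   - Fallback: brominate the lateral anion (LDA, then BrCCl2CCl2Br) to give 6-(bromomethyl)pyranone. Couple it with the alkenylalane from step 5, taken before the iodine quench, using CuCl catalysis in an SN2-type allylic-style coupling.
2. **Step 3 (Cu-catalysed methoxylation).** Methanol or methoxide may open the lactone, or conversion may be low.
   - Fallback: Miyaura borylation of 3 (B2pin2, Pd), then oxidation to the 3-hydroxypyranone (H2O2/NaOH), then O-methylation (MeI, K2CO3).
3. **Step 2 (C3 iodination).** It may be unselective, or the iodide may be unstable.
   - Fallback: skip steps 2 and 3 by building the core directly. Acylate methyl 2-methylacetoacetate with methoxyacetyl chloride to give the enol ester. Cyclise it by Dieckmann condensation (KOtBu) to 4-hydroxy-3-methoxy-5,6-dimethylpyranone, then methylate the 4-OH to give 4.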